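Everything rests on reading the cyclopentanol ring (C1–C2–C3–C3a–C8a) as a C3 cyclopentanone that awaits isopropyl addition, and that ketone as the hydroacylation product of a 4-pentenal whose C3a–C8a bond, with the methyl-bearing quaternary C8a, is a Claisen bond. One operation therefore converts an acyclic allyl vinyl ether into the cyclopentanone: [3,3] shift (C3a–C8a), then rhodium-catalysed hydroacylation (C2–C3). The precursor is the (E)-enol ether of a β-silyloxy aldehyde with (E)-3-methylhexa-2,5-dien-1-ol; its single carbinol centre (future C4) relays configuration to C3a and C8a. Ring-closing metathesis (C6=C7) then closes the seven-membered ring.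

Key step: step 6

Remark: the SMILES is read as the (3R,3aS,4S,8aR) enantiomer (trans ring fusion, C3 hydroxyl cis to the C8a methyl); atoms of all intermediates carry the octahydroazulene numbers of the target.

Step 1
Reactants: 1 3-(trimethylsilyl)prop-2-ynal; 2 (2-methylprop-2-en-1-yl)magnesium chloride
Product: 6 (3S)-5-methylhex-5-en-1-yn-3-ol, via methallylborane 3 (not isolated), via borinate ester 4 (not isolated), via silyl alkynol 5 (not isolated)
Conditions: (−)-B-methoxydiisopinocampheylborane, Et2O, 0 °C; then 1, −78 °C → rt; then NaOH, H2O2, MeOH/H2O, rt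
Reagents that add atoms: none
Why: Brown-type asymmetric methallylboration through a chair transition state, with the isopinocampheyl groups selecting the aldehyde face, should set the (S)-carbinol (future C4), and the alkaline peroxide work-up should also cleave the C(sp)–Si bond.

Step 2
Reactants: 6 (3S)-5-methylhex-5-en-1-yn-3-ol
Product: 7 tert-butyldimethyl{[(3S)-5-methylhex-5-en-1-yn-3-yl]oxy}silane
Conditions: t-BuMe2SiCl, imidazole, DMF, rt
Reagents that add atoms: tert-butyldimethylsilyl chloride, CC(C)(C)[Si](C)(C)Cl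
Why: Imidazole-promoted silylation of the secondary propargylic alcohol is routine and leaves the stereocentre untouched.

Step 3
Reactants: 7 tert-butyldimethyl{[(3S)-5-methylhex-5-en-1-yn-3-yl]oxy}silane
Product: 9 tert-butyl{[(1E,3S)-1-iodo-5-methylhexa-1,5-dien-3-yl]oxy}dimethylsilane, via alkenylzirconocene chloride 8 (not isolated)
Conditions: Cp2Zr(H)Cl, THF, rt; then I2, 0 °C
Reagents that add atoms: iodine, II
Why: Hydrozirconation (Schwartz reagent) adds syn and anti-Markovnikov to the terminal alkyne much faster than to the 1,1-disubstituted alkene, and iodinolysis with retention should give the (E)-iodide.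

Step 4
Reactants: 10 pent-1-en-4-yne
Product: 12 (2E)-3-methylhexa-2,5-dien-1-ol, via alkenylalane 11 (not isolated)
Conditions: AlMe3, Cp2ZrCl2 (cat.), CH2Cl2, 0 °C → rt; then n-BuLi, (CH2O)n, THF, −78 °C → rt; aq. HCl
Reagents that add atoms: trimethylaluminium, C[Al](C)C; paraformaldehyde (as formaldehyde), C=O
Why: Negishi zirconium-catalysed carboalumination adds methyl and aluminium syn across the alkyne (aluminium at the terminus), which fixes the (E)-trisubstituted alkene before the alanate adds to formaldehyde, while the terminal alkene is inert under these conditions.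

Step 5
Reactants: 9 tert-butyl{[(1E,3S)-1-iodo-5-methylhexa-1,5-dien-3-yl]oxy}dimethylsilane; 12 (2E)-3-methylhexa-2,5-dien-1-ol
Product: 13 tert-butyldimethyl{[(1E,3S)-5-methyl-1-{[(2E)-3-methylhexa-2,5-dien-1-yl]oxy}hexa-1,5-dien-3-yl]oxy}silane
Conditions: CuI (10 mol %), 3,4,7,8-tetramethyl-1,10-phenanthroline (20 mol %), Cs2CO3, toluene, 80 °C
Reagents that add atoms: none
Why: Copper-catalysed Ullmann-type C–O coupling of an alkenyl iodide with an allylic alcohol retains the alkene geometry and should give the (E,E)-allyl vinyl ether, the temperature being held at 80 °C to limit premature rearrangement.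

Step 6
Reactants: 13 tert-butyldimethyl{[(1E,3S)-5-methyl-1-{[(2E)-3-methylhexa-2,5-dien-1-yl]oxy}hexa-1,5-dien-3-yl]oxy}silane
Product: 15 (2S,3R)-2-[(1S)-1-{[tert-butyl(dimethyl)silyl]oxy}-3-methylbut-3-en-1-yl]-3-methyl-3-(prop-2-en-1-yl)cyclopentan-1-one, via aldehyde 14 (not isolated)
Conditions: ClCH2CH2Cl, 130 °C (sealed tube); then [Rh(nbd)(Ph2PCH2CH2PPh2)]BF4 (nbd = norbornadiene, C7H8; 5 mol %, pre-treated with H2), 60 °C
Reagents that add atoms: none
Why: Heating effects a [3,3]-sigmatropic (Claisen) rearrangement of the allyl vinyl ether through a chair transition state, forming the C3a–C8a bond and releasing 4-pentenal 14; the cationic monovalent rhodium catalyst then inserts into the formyl C–H bond, the acyl rhodium hydride adds across the adjacent vinyl group (hydride to the internal carbon) and C–C reductive elimination forms the C2–C3 bond (intramolecular hydroacylation). The closest known reaction types are the one-pot Claisen rearrangement–hydroacylation of allyl vinyl ethers to cyclopentanones and the rhodium-catalysed cyclisation of 3,3-disubstituted 4-pentenals. Only the cyclopentanone ring closes, by reductive elimination from a six-membered acyl rhodacycle (net anti-Markovnikov addition of the aldehyde C–H to the vinyl group); the seven-membered ring is left for step 7. C8a and C3a arise together in the chair: the (E)-enol ether and the (E)-allyl unit place the silyloxyalkyl chain and the allyl group equatorial and the methyl axial, which puts the side chain cis to the methyl and trans to the allyl group on the future ring. The absolute sense is relayed from the silyloxy stereocentre (future C4), whose enol ether should be attacked on the face that keeps the C–O bond inside and the methallyl carbon anti to the forming bond, giving the anti (3aS,4S) relationship. The step needs this facial selectivity and chemoselective hydroacylation, the latter being secured because only the vinyl group reaches the acyl rhodium hydride in the fast 4-pentenal mode, whereas the allyl and methallyl groups would need the slower 5-hexenal mode.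

Step 7
Reactants: 15 (2S,3R)-2-[(1S)-1-{[tert-butyl(dimethyl)silyl]oxy}-3-methylbut-3-en-1-yl]-3-methyl-3-(prop-2-en-1-yl)cyclopentan-1-one
Product: 16 (3aS,4S,8aR)-4-{[tert-butyl(dimethyl)silyl]oxy}-6,8a-dimethyl-1,2,4,5,8,8a-hexahydroazulen-3(3aH)-one
Conditions: second-generation Grubbs catalyst RuCl2(=CHPh)(PCy3)(H2IMes) (5 mol %), CH2Cl2 (0.005 M), 40 °C
Reagents that add atoms: none
Why: Ring-closing metathesis between the allyl and methallyl groups, the only alkenes left, should form the trisubstituted C6=C7 bond of the trans-fused seven-membered ring without touching a stereocentre.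

Step 8
Reactants: 16 (3aS,4S,8aR)-4-{[tert-butyl(dimethyl)silyl]oxy}-6,8a-dimethyl-1,2,4,5,8,8a-hexahydroazulen-3(3aH)-one
Product: 17 (3R,3aS,4S,8aR)-4-{[tert-butyl(dimethyl)silyl]oxy}-6,8a-dimethyl-3-(propan-2-yl)-1,2,3,3a,4,5,8,8a-octahydroazulen-3-ol
Conditions: i-PrMgCl, CeCl3, THF, −78 °C → 0 °C
Reagents that add atoms: isopropylmagnesium chloride, CC(C)[Mg]Cl
Why: Organocerium (Imamoto-type) 1,2-addition suppresses enolisation and β-elimination, and attack on the ketone face of H3a, away from the C8a methyl and the C4 carbon, should give the (3R) alcohol with the hydroxyl cis to the angular methyl.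

Step 9
Reactants: 17 (3R,3aS,4S,8aR)-4-{[tert-butyl(dimethyl)silyl]oxy}-6,8a-dimethyl-3-(propan-2-yl)-1,2,3,3a,4,5,8,8a-octahydroazulen-3-ol
Product: 18 (3R,3aS,4S,8aR)-6,8a-dimethyl-3-(propan-2-yl)-1,2,3,3a,4,5,8,8a-octahydroazulene-3,4-diol
Conditions: Bu4NF, THF, rt → 50 °C
Reagents that add atoms: none
Why: Fluoride cleaves the Si–O bond and should free the secondary alcohol without affecting the tertiary alcohol, the alkene or any stereocentre.

Step 10
Reactants: 18 (3R,3aS,4S,8aR)-6,8a-dimethyl-3-(propan-2-yl)-1,2,3,3a,4,5,8,8a-octahydroazulene-3,4-diol; 19 2,2-dimethyl-4H-1,3-benzodioxin-4-one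
Product: 20 (3R,3aS,4S,8aR)-3-hydroxy-6,8a-dimethyl-3-(propan-2-yl)-1,2,3,3a,4,5,8,8a-octahydroazulen-4-yl 2-hydroxybenzoate
Conditions: NaN(SiMe3)2 (1.1 equiv), THF, 0 °C; then 19, 0 °C → rt; AcOH quench
Reagents that add atoms: none
Why: The secondary alkoxide should open the benzodioxinone by acyl transfer with loss of acetone, unveiling the free phenol directly, while the hindered tertiary hydroxyl stays unacylated and C4 keeps its configuration.

Compound list
1 | 3-(trimethylsilyl)prop-2-ynal | C[Si](C)(C)C#CC=O | starting material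
2 | (2-methylprop-2-en-1-yl)magnesium chloride | C=C(C)C[Mg]Cl | starting material
3 | (−)-B-(2-methylprop-2-en-1-yl)diisopinocampheylborane | C=C(C)CB([C@@H]1C[C@@H]2C[C@H]([C@H]1C)C2(C)C)[C@@H]1C[C@@H]2C[C@H]([C@H]1C)C2(C)C | intermediate (not isolated)
4 | (3S)-5-methyl-1-(trimethylsilyl)hex-5-en-1-yn-3-yl diisopinocampheylborinate | C[Si](C)(C)C#C[C@@H](OB([C@@H]1C[C@@H]2C[C@H]([C@H]1C)C2(C)C)[C@@H]1C[C@@H]2C[C@H]([C@H]1C)C2(C)C)CC(C)=C | intermediate (not isolated)
5 | (3S)-5-methyl-1-(trimethylsilyl)hex-5-en-1-yn-3-ol | C[Si](C)(C)C#C[C@@H](O)CC(C)=C | intermediate (not isolated)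
6 | (3S)-5-methylhex-5-en-1-yn-3-ol | C#C[C@@H](O)CC(C)=C | intermediate
7 | tert-butyldimethyl{[(3S)-5-methylhex-5-en-1-yn-3-yl]oxy}silane | C#C[C@@H](O[Si](C)(C)C(C)(C)C)CC(C)=C | intermediate
8 | chlorobis(cyclopentadienyl)[(1E,3S)-3-{[tert-butyl(dimethyl)silyl]oxy}-5-methylhexa-1,5-dien-1-yl]zirconium | Cl[Zr](/C=C/[C@@H](O[Si](C)(C)C(C)(C)C)CC(C)=C)(C1C=CC=C1)C1C=CC=C1 | intermediate (not isolated)
9 | tert-butyl{[(1E,3S)-1-iodo-5-methylhexa-1,5-dien-3-yl]oxy}dimethylsilane | I/C=C/[C@@H](O[Si](C)(C)C(C)(C)C)CC(C)=C | intermediate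
10 | pent-1-en-4-yne | C=CCC#C | starting material
11 | dimethyl[(1E)-2-methylpenta-1,4-dien-1-yl]alumane | C=CCC(/C)=C/[Al](C)C | intermediate (not isolated)
12 | (2E)-3-methylhexa-2,5-dien-1-ol | OC/C=C(\C)CC=C | intermediate
13 | tert-butyldimethyl{[(1E,3S)-5-methyl-1-{[(2E)-3-methylhexa-2,5-dien-1-yl]oxy}hexa-1,5-dien-3-yl]oxy}silane | C=CCC(/C)=C/CO/C=C/[C@@H](O[Si](C)(C)C(C)(C)C)CC(C)=C | intermediate
14 | (2S,3S)-2-[(1S)-1-{[tert-butyl(dimethyl)silyl]oxy}-3-methylbut-3-en-1-yl]-3-ethenyl-3-methylhex-5-enal | C=CC[C@@](C)(C=C)[C@H](C=O)[C@@H](O[Si](C)(C)C(C)(C)C)CC(C)=C | intermediate (not isolated)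
15 | (2S,3R)-2-[(1S)-1-{[tert-butyl(dimethyl)silyl]oxy}-3-methylbut-3-en-1-yl]-3-methyl-3-(prop-2-en-1-yl)cyclopentan-1-one | O=C1CC[C@](C)(CC=C)[C@H]1[C@@H](O[Si](C)(C)C(C)(C)C)CC(C)=C | intermediate
16 | (3aS,4S,8aR)-4-{[tert-butyl(dimethyl)silyl]oxy}-6,8a-dimethyl-1,2,4,5,8,8a-hexahydroazulen-3(3aH)-one | CC1=CC[C@@]2(C)CCC(=O)[C@@H]2[C@@H](O[Si](C)(C)C(C)(C)C)C1 | intermediate
17 | (3R,3aS,4S,8aR)-4-{[tert-butyl(dimethyl)silyl]oxy}-6,8a-dimethyl-3-(propan-2-yl)-1,2,3,3a,4,5,8,8a-octahydroazulen-3-ol | CC1=CC[C@@]2(C)CC[C@@](O)(C(C)C)[C@@H]2[C@@H](O[Si](C)(C)C(C)(C)C)C1 | intermediate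
18 | (3R,3aS,4S,8aR)-6,8a-dimethyl-3-(propan-2-yl)-1,2,3,3a,4,5,8,8a-octahydroazulene-3,4-diol | CC1=CC[C@@]2(C)CC[C@@](O)(C(C)C)[C@@H]2[C@@H](O)C1 | intermediate
19 | 2,2-dimethyl-4H-1,3-benzodioxin-4-one | CC1(C)OC(=O)c2ccccc2O1 | starting material
20 | (3R,3aS,4S,8aR)-3-hydroxy-6,8a-dimethyl-3-(propan-2-yl)-1,2,3,3a,4,5,8,8a-octahydroazulen-4-yl 2-hydroxybenzoate | CC1=CC[C@@]2(C)CC[C@@](O)(C(C)C)[C@@H]2[C@@H](OC(=O)c2ccccc2O)C1 | target

Total step count: 10. Longest linear sequence: 9 steps (steps 1, 2, 3, 5, 6, 7, 8, 9 and 10; step 4 supplies the second fragment).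

Steps most likely to fail

Step 6 (key step). The allyl terminus may add to the enol ether face syn to the silyloxy group, so that the sense of induction from the carbinol centre is reversed; the chair would still fix C3a against C8a. The fallback uses the carbinol only as a relay and resets it at the end. It sets out from 1 and 2, rerunning steps 1 to 9 with (+)-B-methoxydiisopinocampheylborane. Step 1 then passes through (+)-methallylborane F1, borinate ester F2 and silyl alkynol F3 to (R)-alkynol F4. Silylation gives silyl ether F5, hydrozirconation–iodination via alkenylzirconium F6 gives (R)-iodide F7, and coupling with 12 gives (R)-ether F8. The rearrangement–hydroacylation should now give, via aldehyde F9, cyclopentanone F10 with the ring centres as in 15. Metathesis, isopropyl addition and desilylation give ketone F11, silyl ether alcohol F12 and the C4-epimeric diol F13. Dess–Martin oxidation of the secondary hydroxyl gives hydroxy ketone F14. Reduction with Me4NBH(OAc)3, delivered from the C3 hydroxyl (Evans–Saksena anti reduction), should set the (4S) carbinol and brings the route back at 18.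

Step 8. β-Hydride transfer from the isopropyl reagent (reduction of the ketone) and enolisation with loss of the β-silyloxy group may outrun addition. The fallback sets out from 16: isopropenylmagnesium bromide with CeCl3, an sp2 nucleophile that cannot reduce in this way, should give isopropenyl carbinol F15 by the same facial preference. Hydrogenation of its 1,1-disubstituted alkene with H2 and RhCl(PPh3)3, which spares the trisubstituted ring alkene, brings the route back at 17.

Step 5. The coupling needs base and heat, under which a premature [3,3] shift followed by aldol reaction or elimination of the silyloxy aldehyde, or slow oxidative addition, may erode the ether. The fallback sets out from 7: hydroboration with pinacolborane catalysed by Cp2Zr(H)Cl should give (E)-alkenylboronate F16. Oxidative C–O coupling of F16 with 12 by Cu(OAc)2 and Et3N at room temperature brings the route back at 13.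

Further compounds
F1 | step 6 | (+)-B-(2-methylprop-2-en-1-yl)diisopinocampheylborane | C=C(C)CB([C@H]1C[C@H]2C[C@@H]([C@@H]1C)C2(C)C)[C@H]1C[C@H]2C[C@@H]([C@@H]1C)C2(C)C
F2 | step 6 | (3R)-5-methyl-1-(trimethylsilyl)hex-5-en-1-yn-3-yl diisopinocampheylborinate | C[Si](C)(C)C#C[C@H](OB([C@H]1C[C@H]2C[C@@H]([C@@H]1C)C2(C)C)[C@H]1C[C@H]2C[C@@H]([C@@H]1C)C2(C)C)CC(C)=C
F3 | step 6 | (3R)-5-methyl-1-(trimethylsilyl)hex-5-en-1-yn-3-ol | C[Si](C)(C)C#C[C@H](O)CC(C)=C
F4 | step 6 | (3R)-5-methylhex-5-en-1-yn-3-ol | C#C[C@H](O)CC(C)=C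
F5 | step 6 | tert-butyldimethyl{[(3R)-5-methylhex-5-en-1-yn-3-yl]oxy}silane | C#C[C@H](O[Si](C)(C)C(C)(C)C)CC(C)=C
F6 | step 6 | chlorobis(cyclopentadienyl)[(1E,3R)-3-{[tert-butyl(dimethyl)silyl]oxy}-5-methylhexa-1,5-dien-1-yl]zirconium | Cl[Zr](/C=C/[C@H](O[Si](C)(C)C(C)(C)C)CC(C)=C)(C1C=CC=C1)C1C=CC=C1
F7 | step 6 | tert-butyl{[(1E,3R)-1-iodo-5-methylhexa-1,5-dien-3-yl]oxy}dimethylsilane | I/C=C/[C@H](O[Si](C)(C)C(C)(C)C)CC(C)=C
F8 | step 6 | tert-butyldimethyl{[(1E,3R)-5-methyl-1-{[(2E)-3-methylhexa-2,5-dien-1-yl]oxy}hexa-1,5-dien-3-yl]oxy}silane | C=CCC(/C)=C/CO/C=C/[C@H](O[Si](C)(C)C(C)(C)C)CC(C)=C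
F9 | step 6 | (2S,3S)-2-[(1R)-1-{[tert-butyl(dimethyl)silyl]oxy}-3-methylbut-3-en-1-yl]-3-ethenyl-3-methylhex-5-enal | C=CC[C@@](C)(C=C)[C@H](C=O)[C@H](O[Si](C)(C)C(C)(C)C)CC(C)=C
F10 | step 6 | (2S,3R)-2-[(1R)-1-{[tert-butyl(dimethyl)silyl]oxy}-3-methylbut-3-en-1-yl]-3-methyl-3-(prop-2-en-1-yl)cyclopentan-1-one | O=C1CC[C@](C)(CC=C)[C@H]1[C@H](O[Si](C)(C)C(C)(C)C)CC(C)=C
F11 | step 6 | (3aS,4R,8aR)-4-{[tert-butyl(dimethyl)silyl]oxy}-6,8a-dimethyl-1,2,4,5,8,8a-hexahydroazulen-3(3aH)-one | CC1=CC[C@@]2(C)CCC(=O)[C@@H]2[C@H](O[Si](C)(C)C(C)(C)C)C1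
F12 | step 6 | (3R,3aS,4R,8aR)-4-{[tert-butyl(dimethyl)silyl]oxy}-6,8a-dimethyl-3-(propan-2-yl)-1,2,3,3a,4,5,8,8a-octahydroazulen-3-ol | CC1=CC[C@@]2(C)CC[C@@](O)(C(C)C)[C@@H]2[C@H](O[Si](C)(C)C(C)(C)C)C1
F13 | step 6 | (3R,3aS,4R,8aR)-6,8a-dimethyl-3-(propan-2-yl)-1,2,3,3a,4,5,8,8a-octahydroazulene-3,4-diol | CC1=CC[C@@]2(C)CC[C@@](O)(C(C)C)[C@@H]2[C@H](O)C1
F14 | step 6 | (3R,3aR,8aR)-3-hydroxy-6,8a-dimethyl-3-(propan-2-yl)-1,2,3,3a,8,8a-hexahydroazulen-4(5H)-one | CC1=CC[C@@]2(C)CC[C@@](O)(C(C)C)[C@@H]2C(=O)C1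
F15 | step 8 | (3S,3aS,4S,8aR)-4-{[tert-butyl(dimethyl)silyl]oxy}-6,8a-dimethyl-3-(prop-1-en-2-yl)-1,2,3,3a,4,5,8,8a-octahydroazulen-3-ol | CC1=CC[C@@]2(C)CC[C@@](O)(C(C)=C)[C@@H]2[C@@H](O[Si](C)(C)C(C)(C)C)C1
F16 | step 5 | tert-butyldimethyl{[(1E,3S)-5-methyl-1-(4,4,5,5-tetramethyl-1,3,2-dioxaborolan-2-yl)hexa-1,5-dien-3-yl]oxy}silane | CC1(C)OB(/C=C/[C@@H](O[Si](C)(C)C(C)(C)C)CC(C)=C)OC1(C)C
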